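## Retrosynthetic overview

1. **Feature.** The strategy rests on the 2,6-cis 5,6-dihydro-2H-pyran ring O1–C2–C3=C4–C4a–C8a (2H-chromene numbering), with its C3=C4 alkene and H-2, H-4a and H-8a all cis. This is the retron of a [3,3] ring contraction. Cutting C4a–C8a and re-making C3–O(acyl) gives a trans-5-decalinyl-6-[(E)-alkenyl]-1,4-dioxan-2-one.
2. **Cyclohexenone ring (last).** C7=C8 is made by RCM of a C8a vinyl group (from the C8 carboxyl) with an isopropenyl carbinol arm. The C6 carbinol then goes to the ketone, and the acetate follows.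
3. **Dioxanone.** The C3–C4 bond comes from chelation-controlled addition of an (E)-alkenylmagnesium reagent to an α-alkoxy aldehyde. The O1–C8a ether (tert-butyl bromoacetate) is installed earlier, while C2–OH is the only hydroxyl, so no diol regiochemistry arises.
4. **Aldehyde from (+)-sclareolide.** C6'=C7' is made by dehydration/isomerisation, OsO4/relactonisation (C8'–O restored on the α face) and syn elimination. α-Face enolate hydroxylation then sets C2.
5. **Ring order.** Decalin (chiral pool) → dioxanone (step 18) → dihydropyran (step 19) → cyclohexenone (step 23).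

Key step: step 19

**Remark on numbering.** The oxabicycle is numbered as 2H-chromene (O1 … C8a). Decalin atoms carry labdane numbers with a prime. The two-carbon arm of sclareolide is C11 (= chromene C2) and C12 (= chromene C3). "Dec" is the drim-6'-en-9'-yl group: 5'α-H, 9'α-H, 10'β-Me, 8'β-Me, 8'α-OSiEt3.

**Remark on the chemistry.** The C6 carbonyl is carried as the PMB ether of the (R)-carbinol and not as a ketal. A β,γ-unsaturated isopropenyl ketone cannot be ketalised without the unsaturation moving into conjugation. The configuration at C6 has no consequence and is erased in step 25.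

## Route

Step 1
Reactants: 1 (+)-sclareolide
Product: 3 methyl 8'α-hydroxy-13,14,15,16-tetranorlabdan-12-oate, via potassium 8'α-hydroxy-13,14,15,16-tetranorlabdan-12-oate 2 (not isolated)
Conditions: KOH, MeOH–H2O, reflux; evaporate; MeI, DMF, rt
Reagents that add atoms: potassium hydroxide [K+].[OH-]; iodomethane CI
Why: Saponification of the γ-lactone followed by SN2 O-methylation of the dry carboxylate runs under non-acidic conditions, so the tertiary hydroxy ester cannot relactonise and no stereocentre is touched.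

Step 2
Reactants: 3 methyl 8'α-hydroxy-13,14,15,16-tetranorlabdan-12-oate
Product: 4 methyl 13,14,15,16-tetranorlabd-8'(17')-en-12-oate (exocyclic methylene)
Conditions: SOCl2, pyridine, CH2Cl2, −78 °C
Reagents that add atoms: none
Why: In this E2 dehydration via the chlorosulfite the equatorial C8'–O bond has no antiperiplanar ring C–H, so proton loss from the freely rotating methyl group should dominate, and any Δ7' isomer formed alongside is harmless because step 3 converges on it.

Step 3
Reactants: 4 methyl 13,14,15,16-tetranorlabd-8'(17')-en-12-oate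
Product: 5 methyl 13,14,15,16-tetranorlabd-7'-en-12-oate
Conditions: Co(salen-tBu,tBu)Cl (cat.), PhSiH3 (cat.), benzene, rt, Ar
Reagents that add atoms: none
Why: In this cobalt-hydride MHAT (radical) alkene isomerisation, reversible H-atom transfer gives the tertiary C8' radical, and H abstraction from the open C7' methylene rather than the shielded C9' methine should give the trisubstituted alkene, which is too hindered to re-enter the cycle.

Step 4
Reactants: 5 methyl 13,14,15,16-tetranorlabd-7'-en-12-oate
Product: 7 7'α-hydroxysclareolide (trans-fused 8'α,12-olide, axial 7'α-OH cis to C8'–O), via methyl 7'α,8'α-dihydroxy-13,14,15,16-tetranorlabdan-12-oate 6 (not isolated)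
Conditions: OsO4 (cat.), NMO, acetone–H2O, rt; then p-TsOH (cat.), CH2Cl2, rt
Reagents that add atoms: N-methylmorpholine N-oxide C[N+]1([O-])CCOCC1; water O
Why: Upjohn dihydroxylation from the α face (the β face is blocked by the axial C10' methyl and the C9' side chain) sets 7'α-OH and restores the 8'α-O/8'β-Me centre, and acid-catalysed lactonisation re-forms the trans γ-lactone, which masks C8'–O as an acyl group.

Step 5
Reactants: 7 7'α-hydroxysclareolide
Product: 8 6',7'-didehydrosclareolide
Conditions: Burgess reagent, benzene, 50 → 80 °C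
Reagents that add atoms: none
Why: In this Burgess dehydration (thermal syn Ei elimination of the sulfamate) C8' is quaternary, so only the cis 6'α-H can be taken and C6'=C7' is the only possible alkene, while the electron-poor acyloxy group at C8' disfavours ionisation and methyl shift.

Step 6
Reactants: 8 6',7'-didehydrosclareolide
Product: 10 (11S)-11-hydroxy-6',7'-didehydrosclareolide (OH on the α face, cis to H-9'), via potassium enolate of 8 9 (not isolated)
Conditions: KHMDS, THF, −78 °C; 2-(phenylsulfonyl)-3-phenyloxaziridine, −78 °C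
Reagents that add atoms: 2-(phenylsulfonyl)-3-phenyloxaziridine O=S(=O)(c1ccccc1)N1OC1c1ccccc1
Why: In this Davis oxidation of the lactone enolate the oxaziridine approaches from the α face, cis to H-9' and away from the axial C8' and C10' methyl groups, which sets C11 (chromene C2).

Step 7
Reactants: 10 (11S)-11-hydroxy-6',7'-didehydrosclareolide; 11 tert-butyl bromoacetate
Product: 12 (11S)-11-(tert-butoxycarbonylmethoxy)-6',7'-didehydrosclareolide
Conditions: NaH, Bu4NI (cat.), THF–DMF, 0 °C → rt
Reagents that add atoms: none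
Why: This Williamson etherification with a very reactive α-bromo ester builds the O1–C8a bond while C11–OH is the only hydroxyl, so the regiochemical problem of a free 11,12-diol never arises, and the α-ether drawn is also the less hindered epimer should C11 equilibrate.

Step 8
Reactants: 12 (11S)-11-(tert-butoxycarbonylmethoxy)-6',7'-didehydrosclareolide
Product: 13 (11S)-8'α-hydroxy-11-(tert-butoxycarbonylmethoxy)-N-methoxy-N-methyl-13,14,15,16-tetranorlabd-6'-en-12-amide
Conditions: MeNH(OMe)·HCl, i-PrMgCl, THF, −20 → 0 °C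
Reagents that add atoms: N,O-dimethylhydroxylamine hydrochloride CNOC.Cl
Why: In this Weinreb aminolysis with the magnesium amide, the α-alkoxy γ-lactone is attacked much faster than the hindered tert-butyl ester, and the basic, non-Lewis-acidic medium spares the allylic tertiary C8'–O bond.

Step 9
Reactants: 13 hydroxy Weinreb amide
Product: 14 8'-O-triethylsilyl ether of 13
Conditions: TESOTf, 2,6-lutidine, CH2Cl2, −78 → 0 °C
Reagents that add atoms: triethylsilyl triflate CC[Si](CC)(CC)OS(=O)(=O)C(F)(F)F
Why: Silyl triflate silylation of the hindered tertiary allylic alcohol under lutidine buffering at low temperature, conditions that tert-butyl esters and Weinreb amides tolerate, blocks relactonisation and later lactol formation.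

Step 10
Reactants: 14 TES-protected Weinreb amide
Product: 15 (11S)-11-(tert-butoxycarbonylmethoxy)-8'α-(triethylsilyloxy)-13,14,15,16-tetranorlabd-6'-en-12-al
Conditions: DIBAL-H, THF, −78 °C
Reagents that add atoms: none
Why: Reduction of a Weinreb amide stops at the chelated tetrahedral aluminate and releases the aldehyde on work-up, and the tert-butyl ester is reduced only slowly at −78 °C.

Step 11
Reactants: 16 methacrolein; 17 propargyl bromide
Product: 19 (±)-2-methylhex-1-en-5-yn-3-ol, via allenylzinc bromide 18 (not isolated)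
Conditions: Zn (activated), THF, 0 °C → rt
Reagents that add atoms: none
Why: In this zinc Barbier propargylation the allenylzinc species adds 1,2 to the enal through an SE2' transition state and gives the homopropargylic alcohol.

Step 12
Reactants: 19 (±)-2-methylhex-1-en-5-yn-3-ol
Product: 20 (R)-2-methylhex-1-en-5-yn-3-ol
Conditions: Ti(Oi-Pr)4, L-(+)-DIPT, t-BuOOH (0.6 equiv), 4 Å MS, CH2Cl2, −20 °C
Reagents that add atoms: none
Why: In this Sharpless kinetic resolution with L-(+)-DIPT the (S)-allylic alcohol is epoxidised fast and the (R)-alcohol is recovered, and the centre only serves to keep all later intermediates single compounds.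

Step 13
Reactants: 20 (R)-2-methylhex-1-en-5-yn-3-ol
Product: 21 (R)-3-(4-methoxybenzyloxy)-2-methylhex-1-en-5-yne
Conditions: NaH, PMBCl, Bu4NI (cat.), THF–DMF, 0 °C → rt
Reagents that add atoms: 4-methoxybenzyl chloride COc1ccc(CCl)cc1
Why: This Williamson etherification installs a PMB group that is orthogonal to the silyl ethers and inert to organolithiums, amide bases and ruthenium carbenes.

Step 14
Reactants: 21 PMB ether
Product: 23 (5R)-5-(4-methoxybenzyloxy)-6-methylhept-6-en-2-yn-1-ol, via lithium acetylide of 21 22 (not isolated)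
Conditions: n-BuLi, THF, −78 °C; (CH2O)n, −78 °C → rt
Reagents that add atoms: formaldehyde (as paraformaldehyde) C=O
Why: Hydroxymethylation of the lithium acetylide supplies the carbon of the future CH2OAc group.

Step 15
Reactants: 23 propargylic alcohol
Product: 25 (2E,5R)-2-iodo-5-(4-methoxybenzyloxy)-6-methylhepta-2,6-dien-1-ol, via (2E,5R)-2-(tributylstannyl)-5-(4-methoxybenzyloxy)-6-methylhepta-2,6-dien-1-ol 24 (not isolated)
Conditions: Bu3SnH, PdCl2(PPh3)2 (cat.), THF, 0 °C → rt; then I2, 0 °C
Reagents that add atoms: iodine II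
Why: Pd-catalysed syn hydrostannation places tin on the alkyne carbon next to the inductively withdrawing CH2OH group, and iododestannylation with retention gives the alkene in which CH2OH and the C5 chain are cis.

Step 16
Reactants: 25 iodo allylic alcohol
Product: 26 (2E,5R)-1-(tert-butyldimethylsilyloxy)-2-iodo-5-(4-methoxybenzyloxy)-6-methylhepta-2,6-diene
Conditions: TBSCl, imidazole, CH2Cl2, rt
Reagents that add atoms: tert-butyldimethylsilyl chloride CC(C)(C)[Si](C)(C)Cl
Why: This is a standard silylation of the primary allylic alcohol.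

Step 17
Reactants: 26 alkenyl iodide; 15 α-alkoxy aldehyde
Product: 29 tert-butyl {[(1S,2S,3E,6R)-1-Dec-2-hydroxy-3-(tert-butyldimethylsilyloxymethyl)-6-(4-methoxybenzyloxy)-7-methylocta-3,7-dien-1-yl]oxy}acetate (11,12-syn), via alkenyllithium from 26 27 (not isolated), via alkenylmagnesium bromide from 26 28 (not isolated)
Conditions: 26, t-BuLi (2 equiv), Et2O, −78 °C; MgBr2·OEt2; then 15 + MgBr2·OEt2, CH2Cl2, −78 → −40 °C
Reagents that add atoms: none
Why: In this Cram-chelate addition Mg(II) holds the aldehyde oxygen and the α-ether oxygen syn, and the alkenyl Grignard reagent (made with retention by I–Li exchange and transmetalation) attacks past H-11 and anti to the decalin, which is also the sterically preferred face, so the 11,12-syn (12S) alcohol should result.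

Step 18
Reactants: 29 syn hydroxy tert-butyl ester
Product: 30 (5S,6S)-5-Dec-6-[(1E,4R)-1-(tert-butyldimethylsilyloxymethyl)-4-(4-methoxybenzyloxy)-5-methylhexa-1,5-dien-1-yl]-1,4-dioxan-2-one (trans)
Conditions: NaH (cat.), THF, 0 °C → rt
Reagents that add atoms: none
Why: In this alkoxide-catalysed lactonisation (transesterification) the C12 alkoxide attacks the α-alkoxy-activated ester through a six-membered transition state and expels tert-butoxide, which carries the chain; it is the neighbouring-alkoxide acyl transfer that makes δ-hydroxy tert-butyl esters easy to cleave with base, and both large groups end equatorial.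

Step 19
Reactants: 30 trans-5-Dec-6-alkenyl-1,4-dioxan-2-one
Product: 33 2,6-cis dihydropyran acid (chromene numbering: C2 Dec, C3=C4, C4 CH2OTBS, C4a CH2CH(OPMB)C(Me)=CH2, C8a CO2H; H-2, H-4a, H-8a all cis), via trimethylsilyl ketene acetal of 30 31 (not isolated), via trimethylsilyl ester of 33 32 (not isolated)
Conditions: LiHMDS, TMSCl–Et3N, THF, −78 °C; then toluene, 25 → 110 °C; aq. citric acid
Reagents that add atoms: none
Why: LiHMDS removes one of the only acidic protons (C8a–H2) and TMSCl traps the enolate on oxygen as the endocyclic ketene acetal 31, an allyl vinyl ether (C8a=C8–O–C3–C4=C4a) that undergoes a concerted suprafacial [3,3] shift on warming; this is the Ireland–Claisen rearrangement of 6-alkenyl-1,4-dioxan-2-ones to 5,6-dihydro-2H-pyrans. The pyran ring O1–C2–C3=C4–C4a–C8a closes by ring contraction: C4a–C8a forms across the dioxanone while the C3–O(acyl) bond breaks, the O1–C2 and O1–C8a bonds are carried over intact, and the extruded carbonyl carbon becomes the exocyclic carboxyl C8. The O1–C2 bridge between the termini C8a and C3 allows only a boat (bicyclo[2.2.2]-like) array, which places C2 cis on the new C3=C4 alkene. C8a is controlled by C3: the alkenyl group can reach only the face of the ketene acetal on which it stands, trans to the decalin at C2, and this puts H-8a cis to H-2 (2,6-cis). C4a is controlled by the (E)-alkene geometry: in the boat the C5 chain points away from the dioxanone and H-4a ends cis to H-8a. The step needs O- rather than C-silylation and a shift that is faster than loss of 31, which are secured by the single enolisable site, the single allylic ester, the small TMS group (least eclipsing with the C4 CH2OTBS arm) and the absence of any other acidic or heat-labile group.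

Step 20
Reactants: 33 dihydropyran acid
Product: 34 methyl ester of 33
Conditions: MeI, K2CO3, DMF, rt
Reagents that add atoms: iodomethane CI
Why: This SN2 O-alkylation of the carboxylate is mild enough not to touch C8a.

Step 21
Reactants: 34 methyl ester
Product: 35 C8 aldehyde (CHO at C8a)
Conditions: DIBAL-H, CH2Cl2, −78 °C
Reagents that add atoms: none
Why: In this partial reduction of an α-alkoxy ester the chelated tetrahedral aluminate survives at −78 °C and releases the aldehyde only on work-up.

Step 22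
Reactants: 35 aldehyde
Product: 36 C8a-vinyl dihydropyran (RCM diene)
Conditions: Ph3PCH3Br, KHMDS, THF, 0 °C; then 35, −78 → 0 °C
Reagents that add atoms: methyltriphenylphosphonium bromide C[P+](c1ccccc1)(c1ccccc1)c1ccccc1.[Br-]
Why: Wittig methylenation with the non-stabilised ylide at low temperature should be fast enough to outrun epimerisation at C8a.

Step 23
Reactants: 36 diene
Product: 37 (6R)-6-(4-methoxybenzyloxy)-7-methyl-4-(tert-butyldimethylsilyloxymethyl)-2-Dec-4a,5,6,8a-tetrahydro-2H-chromene (cis-fused)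
Conditions: Grubbs II (cat.), CH2Cl2, 40 °C
Reagents that add atoms: none
Why: In this ring-closing metathesis the catalyst loads on the monosubstituted vinyl group and closes the six-membered ring onto the isopropenyl group (C7=C8), while the ring alkenes C3=C4 and C6'=C7' are unstrained and hindered.

Step 24
Reactants: 37 PMB ether
Product: 38 (6R)-allylic alcohol
Conditions: DDQ, CH2Cl2–pH 7 buffer, 0 °C
Reagents that add atoms: none
Why: Oxidative PMB cleavage (benzylic hydride abstraction, then hydrolysis of the oxocarbenium ion) leaves silyl ethers and alkenes alone, and partial over-oxidation to 39 would be harmless.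

Step 25
Reactants: 38 allylic alcohol
Product: 39 bis-silylated enone (C6 ketone)
Conditions: Dess–Martin periodinane, CH2Cl2, 0 °C → rt
Reagents that add atoms: none
Why: Dess–Martin oxidation of the secondary allylic alcohol gives the enone and erases the auxiliary C6 centre.

Step 26
Reactants: 39 bis-silylated enone
Product: 40 diol (primary allylic OH at C4–CH2, tertiary 8'α-OH)
Conditions: HF·pyridine, pyridine, THF, 0 °C → rt
Reagents that add atoms: none
Why: Fluoride-driven cleavage of both silyl ethers under pyridine buffering keeps the medium too weakly acidic to ionise the tertiary allylic alcohol.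

Step 27
Reactants: 40 diol
Product: 41 CNP0180075.1 (target)
Conditions: Ac2O, pyridine, CH2Cl2, 0 °C
Reagents that add atoms: acetic anhydride CC(=O)OC(C)=O
Why: This is a selective acylation of the primary allylic alcohol, because the hindered tertiary C8'–OH does not acylate without forcing conditions.

## Compound list

1 | (+)-sclareolide | C[C@]12CCCC([C@@H]1CC[C@@]3([C@@H]2CC(=O)O3)C)(C)C | starting material
2 | potassium 8'α-hydroxy-13,14,15,16-tetranorlabdan-12-oate | [K+].[O-]C(=O)C[C@@H]1[C@@]2(C)CCCC(C)(C)[C@@H]2CC[C@@]1(C)O | intermediate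
3 | methyl 8'α-hydroxy-13,14,15,16-tetranorlabdan-12-oate | COC(=O)C[C@@H]1[C@@]2(C)CCCC(C)(C)[C@@H]2CC[C@@]1(C)O | intermediate
4 | methyl 13,14,15,16-tetranorlabd-8'(17')-en-12-oate | COC(=O)C[C@@H]1[C@@]2(C)CCCC(C)(C)[C@@H]2CCC1=C | intermediate
5 | methyl 13,14,15,16-tetranorlabd-7'-en-12-oate | COC(=O)C[C@@H]1[C@@]2(C)CCCC(C)(C)[C@@H]2CC=C1C | intermediate
6 | methyl 7'α,8'α-dihydroxy-13,14,15,16-tetranorlabdan-12-oate | COC(=O)C[C@@H]1[C@@]2(C)CCCC(C)(C)[C@@H]2C[C@@H](O)[C@@]1(C)O | intermediate
7 | 7'α-hydroxysclareolide | O=C1C[C@@H]2[C@@]3(C)CCCC(C)(C)[C@@H]3C[C@@H](O)[C@@]2(C)O1 | intermediate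
8 | 6',7'-didehydrosclareolide | O=C1C[C@@H]2[C@@]3(C)CCCC(C)(C)[C@@H]3C=C[C@@]2(C)O1 | intermediate
9 | potassium enolate of 8 | [K+].[O-]C1=C[C@@H]2[C@@]3(C)CCCC(C)(C)[C@@H]3C=C[C@@]2(C)O1 | intermediate
10 | (11S)-11-hydroxy-6',7'-didehydrosclareolide | O=C1[C@@H](O)[C@@H]2[C@@]3(C)CCCC(C)(C)[C@@H]3C=C[C@@]2(C)O1 | intermediate
11 | tert-butyl bromoacetate | CC(C)(C)OC(=O)CBr | starting material
12 | (11S)-11-(tert-butoxycarbonylmethoxy)-6',7'-didehydrosclareolide | O=C1[C@@H](OCC(=O)OC(C)(C)C)[C@@H]2[C@@]3(C)CCCC(C)(C)[C@@H]3C=C[C@@]2(C)O1 | intermediate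
13 | hydroxy Weinreb amide | CON(C)C(=O)[C@@H](OCC(=O)OC(C)(C)C)[C@@H]1[C@@]2(C)CCCC(C)(C)[C@@H]2C=C[C@@]1(C)O | intermediate
14 | 8'-O-TES Weinreb amide | CON(C)C(=O)[C@@H](OCC(=O)OC(C)(C)C)[C@@H]1[C@@]2(C)CCCC(C)(C)[C@@H]2C=C[C@@]1(C)O[Si](CC)(CC)CC | intermediate
15 | α-alkoxy aldehyde | O=C[C@@H](OCC(=O)OC(C)(C)C)[C@@H]1[C@@]2(C)CCCC(C)(C)[C@@H]2C=C[C@@]1(C)O[Si](CC)(CC)CC | intermediate
16 | methacrolein | C=C(C)C=O | starting material
17 | propargyl bromide | C#CCBr | starting material
18 | allenylzinc bromide | C=C=C[Zn]Br | intermediate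
19 | (±)-2-methylhex-1-en-5-yn-3-ol | C=C(C)C(O)CC#C | intermediate
20 | (R)-2-methylhex-1-en-5-yn-3-ol | C#CC[C@@H](O)C(C)=C | intermediate
21 | (R)-3-(4-methoxybenzyloxy)-2-methylhex-1-en-5-yne | C#CC[C@@H](OCc1ccc(OC)cc1)C(C)=C | intermediate
22 | lithium acetylide of 21 | [Li]C#CC[C@@H](OCc1ccc(OC)cc1)C(C)=C | intermediate
23 | (5R)-5-(4-methoxybenzyloxy)-6-methylhept-6-en-2-yn-1-ol | OCC#CC[C@@H](OCc1ccc(OC)cc1)C(C)=C | intermediate
24 | (2E,5R)-2-(tributylstannyl)-5-(4-methoxybenzyloxy)-6-methylhepta-2,6-dien-1-ol | CCCC[Sn](CCCC)(CCCC)/C(CO)=C/C[C@@H](OCc1ccc(OC)cc1)C(C)=C | intermediate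
25 | (2E,5R)-2-iodo-5-(4-methoxybenzyloxy)-6-methylhepta-2,6-dien-1-ol | I/C(CO)=C/C[C@@H](OCc1ccc(OC)cc1)C(C)=C | intermediate
26 | TBS ether of 25 | I/C(CO[Si](C)(C)C(C)(C)C)=C/C[C@@H](OCc1ccc(OC)cc1)C(C)=C | intermediate
27 | alkenyllithium from 26 | [Li]/C(CO[Si](C)(C)C(C)(C)C)=C/C[C@@H](OCc1ccc(OC)cc1)C(C)=C | intermediate
28 | alkenylmagnesium bromide from 26 | Br[Mg]/C(CO[Si](C)(C)C(C)(C)C)=C/C[C@@H](OCc1ccc(OC)cc1)C(C)=C | intermediate
29 | 11,12-syn hydroxy tert-butyl ester | CC(C)(C)OC(=O)CO[C@@H]([C@@H]1[C@@]2(C)CCCC(C)(C)[C@@H]2C=C[C@@]1(C)O[Si](CC)(CC)CC)[C@@H](O)/C(CO[Si](C)(C)C(C)(C)C)=C/C[C@@H](OCc1ccc(OC)cc1)C(C)=C | intermediate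
30 | trans-5-Dec-6-alkenyl-1,4-dioxan-2-one (key-step precursor) | O=C1CO[C@@H]([C@@H]2[C@@]3(C)CCCC(C)(C)[C@@H]3C=C[C@@]2(C)O[Si](CC)(CC)CC)[C@H](/C(CO[Si](C)(C)C(C)(C)C)=C/C[C@@H](OCc2ccc(OC)cc2)C(C)=C)O1 | intermediate
31 | trimethylsilyl ketene acetal of 30 | C[Si](C)(C)OC1=CO[C@@H]([C@@H]2[C@@]3(C)CCCC(C)(C)[C@@H]3C=C[C@@]2(C)O[Si](CC)(CC)CC)[C@H](/C(CO[Si](C)(C)C(C)(C)C)=C/C[C@@H](OCc2ccc(OC)cc2)C(C)=C)O1 | intermediate
32 | trimethylsilyl ester of 33 | CC(C)(C)[Si](C)(C)OCC1=C[C@H]([C@@H]2[C@@]3(C)CCCC(C)(C)[C@@H]3C=C[C@@]2(C)O[Si](CC)(CC)CC)O[C@H](C(=O)O[Si](C)(C)C)[C@@H]1C[C@@H](OCc2ccc(OC)cc2)C(C)=C | intermediate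
33 | 2,6-cis dihydropyran acid (key-step product) | CC(C)(C)[Si](C)(C)OCC1=C[C@H]([C@@H]2[C@@]3(C)CCCC(C)(C)[C@@H]3C=C[C@@]2(C)O[Si](CC)(CC)CC)O[C@H](C(O)=O)[C@@H]1C[C@@H](OCc2ccc(OC)cc2)C(C)=C | intermediate
34 | methyl ester of 33 | CC(C)(C)[Si](C)(C)OCC1=C[C@H]([C@@H]2[C@@]3(C)CCCC(C)(C)[C@@H]3C=C[C@@]2(C)O[Si](CC)(CC)CC)O[C@H](C(=O)OC)[C@@H]1C[C@@H](OCc2ccc(OC)cc2)C(C)=C | intermediate
35 | C8 aldehyde | CC(C)(C)[Si](C)(C)OCC1=C[C@H]([C@@H]2[C@@]3(C)CCCC(C)(C)[C@@H]3C=C[C@@]2(C)O[Si](CC)(CC)CC)O[C@H](C=O)[C@@H]1C[C@@H](OCc2ccc(OC)cc2)C(C)=C | intermediate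
36 | C8a-vinyl diene | CC(C)(C)[Si](C)(C)OCC1=C[C@H]([C@@H]2[C@@]3(C)CCCC(C)(C)[C@@H]3C=C[C@@]2(C)O[Si](CC)(CC)CC)O[C@H](C=C)[C@@H]1C[C@@H](OCc2ccc(OC)cc2)C(C)=C | intermediate
37 | RCM product, (6R)-PMB ether | CC(C)(C)[Si](C)(C)OCC1=C[C@H]([C@@H]2[C@@]3(C)CCCC(C)(C)[C@@H]3C=C[C@@]2(C)O[Si](CC)(CC)CC)O[C@@H]2C=C(C)[C@H](OCc3ccc(OC)cc3)C[C@H]12 | intermediate
38 | (6R)-allylic alcohol | CC(C)(C)[Si](C)(C)OCC1=C[C@H]([C@@H]2[C@@]3(C)CCCC(C)(C)[C@@H]3C=C[C@@]2(C)O[Si](CC)(CC)CC)O[C@@H]2C=C(C)[C@H](O)C[C@H]12 | intermediate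
39 | bis-silylated enone | CC(C)(C)[Si](C)(C)OCC1=C[C@H]([C@@H]2[C@@]3(C)CCCC(C)(C)[C@@H]3C=C[C@@]2(C)O[Si](CC)(CC)CC)O[C@@H]2C=C(C)C(=O)C[C@H]12 | intermediate
40 | diol | OCC1=C[C@H]([C@@H]2[C@@]3(C)CCCC(C)(C)[C@@H]3C=C[C@@]2(C)O)O[C@@H]2C=C(C)C(=O)C[C@H]12 | intermediate
41 | CNP0180075.1 | CC(=O)OCC1=C[C@H]([C@@H]2[C@@]3(C)CCCC(C)(C)[C@@H]3C=C[C@@]2(C)O)O[C@@H]2C=C(C)C(=O)C[C@H]12 | target

## Step count

Total step count: 27.
Longest linear sequence: 21 (steps 1–10, then 17–27).

## Steps most likely to fail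

**Step 19 (ring contraction).** The enforced boat eclipses the OSiMe3 group on C8 with the C4 CH2OTBS arm. The [3,3] shift may therefore be slower than loss of the ketene acetal by hydrolysis, C-silylation or ketene extrusion at the temperature needed.

The fallback replaces hard enolisation and a thermal silyl ketene acetal with a boron-enolate Claisen rearrangement. It sets out from 30. Soft enolisation with Bu2BOTf and i-Pr2NEt in CH2Cl2 at −78 °C should give the dibutylboron ketene acetal F1. This should rearrange through the same boat on warming to room temperature to the dibutylboryl ester F2. Work-up at pH 7 comes back to the route at 33.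

**Step 17 (fragment union).** Facial selectivity may be poor if the ester carbonyl competes for magnesium and the five-membered chelate is not formed. The basic alkenylmetal may also enolise the neopentyl-type aldehyde or fail to add to it.

The fallback is acylation followed by reduction. It sets out from Weinreb amide 14 and alkenyllithium 27 (from 26) in THF at −78 °C, which should give the enone F3. 1,2-Reduction with L-Selectride at −78 °C under polar Felkin–Anh control, the non-chelation mode that leads to syn diols from α-alkoxy ketones, comes back to the route at 29.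

**Step 18 (lactonisation).** The acyl transfer may stall at the hindered tert-butyl ester. The alkoxide medium may also start silyl migration or premature enolate chemistry of the product.

The fallback changes from alkoxide acyl transfer to ester cleavage followed by carboxyl activation. It sets out from 29. TMSOTf and 2,6-lutidine in CH2Cl2 at 0 °C should give the bis-trimethylsilyl derivative F4. Mild aqueous methanolysis should then give the hydroxy acid F5. EDCI with catalytic DMAP closes the ring and comes back to the route at 30.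

## Further compounds

F1 | step 19 | dibutylboron ketene acetal of 30 | CCCCB(CCCC)OC1=CO[C@@H]([C@@H]2[C@@]3(C)CCCC(C)(C)[C@@H]3C=C[C@@]2(C)O[Si](CC)(CC)CC)[C@H](/C(CO[Si](C)(C)C(C)(C)C)=C/C[C@@H](OCc2ccc(OC)cc2)C(C)=C)O1
F2 | step 19 | dibutylboryl ester of 33 | CC(C)(C)[Si](C)(C)OCC1=C[C@H]([C@@H]2[C@@]3(C)CCCC(C)(C)[C@@H]3C=C[C@@]2(C)O[Si](CC)(CC)CC)O[C@H](C(=O)OB(CCCC)CCCC)[C@@H]1C[C@@H](OCc2ccc(OC)cc2)C(C)=C
F3 | step 17 | C12 enone | CC(C)(C)OC(=O)CO[C@@H]([C@@H]1[C@@]2(C)CCCC(C)(C)[C@@H]2C=C[C@@]1(C)O[Si](CC)(CC)CC)C(=O)/C(CO[Si](C)(C)C(C)(C)C)=C/C[C@@H](OCc1ccc(OC)cc1)C(C)=C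
F4 | step 18 | bis-trimethylsilyl derivative (TMS ester, 12-O-TMS ether) | C[Si](C)(C)OC(=O)CO[C@@H]([C@@H]1[C@@]2(C)CCCC(C)(C)[C@@H]2C=C[C@@]1(C)O[Si](CC)(CC)CC)[C@@H](O[Si](C)(C)C)/C(CO[Si](C)(C)C(C)(C)C)=C/C[C@@H](OCc1ccc(OC)cc1)C(C)=C
F5 | step 18 | hydroxy acid | OC(=O)CO[C@@H]([C@@H]1[C@@]2(C)CCCC(C)(C)[C@@H]2C=C[C@@]1(C)O[Si](CC)(CC)CC)[C@@H](O)/C(CO[Si](C)(C)C(C)(C)C)=C/C[C@@H](OCc1ccc(OC)cc1)C(C)=C
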